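## The problem

Compound 26 is a 3-arylchroman-4-one (isoflavanone): ring A is fused to the pyranone ring C, and ring B is attached at C3 of ring C. The only stereocentre is C3 (R). It is benzylic and α to the C4 ketone, so no other centre can relay chirality to it, and once the ketone exists acid or base can erase it through the enol. Ring A is a methylphloroglucinol whose three oxygens are not equivalent: O1 must be the oxygen that is not next to the C6 methyl, and C4a must lie between O1 and O5. Ring B carries an (E)-geranyl chain ortho to the 4'-hydroxyl. Its two trisubstituted alkenes exclude hydrogenolysis, boranes, electrophilic halogen and hot protic acid, which would close a chroman onto the 4'-oxygen. The 2'-hydroxyl can reach the C4 carbonyl, and acid-driven hemiketalisation and dehydration would give a pterocarpene and destroy C3, so the four phenols must be unmasked last, quickly and gently. The enabling feature is that C3 is the middle carbon of a 2-aryl-1,3-dioxygenated propane: C2 is a CH2–O, C4 is a C=O, and their ring A partners O1 and C4a are ortho to each other. This is the retron of a syn aldol between an arylacetyl unit (C3 and C2) and a ring A benzaldehyde (C4), with the acyl carbon reduced afterwards to the C2 methylene.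

## Retrosynthesis

**26 ⇒ 25.** The four aryl O–CH2OMe bonds are cut. MOM ethers are preferred to benzyl ethers (no hydrogenolysis beside geranyl) and to silyl ethers (silyl migration to carbon in ortho-lithiated intermediates, lability to base). They also support the organolithium chemistry on ring B. The forward step must be fast and mild, because 25 already carries the enolisable C3–H.

**25 ⇒ 24.** The C4 ketone is taken back to the carbinol. Holding C4 at the alcohol level until the penultimate step means C3 is not acidic during auxiliary removal, deallylation and ring closure. The forward step only needs a neutral oxidant.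

**24 ⇒ 23 ⇒ 22.** Ring C is opened at O1–C2. Cutting C4–C4a instead would need a Friedel–Crafts acylation with C3 next to an acylium ion. Cutting O1–C8a would need aryl substitution on a very electron-rich ring. The O1–C2 closure is an ether formation between a phenol and a primary alcohol, available under neutral Mitsunobu conditions. Triol 23 is acyclic and comes from 22 by removing an allyl group from the future O1. Allyl is chosen because zerovalent palladium removes it without touching MOM ethers, the geranyl chain or the acid-labile benzylic carbinol.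

**22 ⇒ 21.** The C2–OH bond is traced to an N-acyl oxazolidinone carbonyl. Reductive cleavage removes the auxiliary and sets the C2 oxidation level in one operation, so no separate hydrolysis and reduction are needed.

**21 ⇒ 12 + 18.** The C3–C4 bond is cut. The neighbouring cuts are C3–C1' (arylation of a preformed chromanone) and C3–H (protonation or hydrogenation of an enol or alkene). Both create the stereocentre beside an existing ketone or alkene and are discussed below. The aldol cut joins two fragments of similar size, builds the whole carbon skeleton and sets C3 in the same event. The forward reaction must give a Z enolate, add to one enolate face, tolerate MOM acetals and alkenes, and accept a hindered, electron-rich aldehyde.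

**12 ⇒ 9 + 10; 9 ⇒ 8 ⇒ 6 + 7; 6 ⇒ 2 + 3; 2 ⇒ 1.** The imide N–C(O) bond is cut to acid 9 and auxiliary 10. The aryl–CH2 bond of ester 8 is cut to aryl bromide 6 and zinc enolate 7. The aryl–geranyl bond is cut to dibromide 2 and geranyl bromide 3. Dibromide 2 comes from 4,6-dibromoresorcinol 1, whose two bromines already mark both carbon substituents of ring B. The sequence asks for selective mono bromine–lithium exchange and a linear (SN2) allylic substitution.

**18 ⇒ 17 ⇒ 16 ⇒ 14 ⇒ 13.** The allyl ether, then the formyl C–C bond, then the phenolic C–O bond are cut. Phenol 16 is symmetric, so ortho-formylation can give only one aldehyde, and the oxygen remote from the methyl group automatically becomes O1. Phenol 16 comes from 2-methylresorcinol 13 by MOM protection and C–H borylation/oxidation at the only unhindered ring position.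

## Roads not taken

**Alternative 1:** asymmetric hydroboration of a 3-aryl-2H-chromene. The cut is C3–H and C4–O across the C3=C4 bond of the chromene A1. In the forward step IpcBH2 adds syn, with hydrogen to C3 and boron to C4, and oxidation gives the trans-(3R,4S)-chroman-4-ol A2, which has the same configuration as 24. Its merit is that ring C is already closed, so neither auxiliary handling nor a Mitsunobu step is needed, and C3 and C4 arise in one operation. Its weak point for this target is the geranyl chain, whose trisubstituted alkenes would be hydroborated as readily as C3=C4. A2 therefore carries bromine as a placeholder, and the chain must be added afterwards by halogen–metal exchange on a molecule that already holds the labile benzylic carbinol, at the cost of extra protection steps. The alkene is also crowded on both sides (the ortho-OMOM of ring B and the peri-OMOM at C5), so the face selectivity of a reagent-controlled addition is hard to predict. The product is an enantiomer mixture that cannot be upgraded by simple separation. On the step count from fragment union to the chroman-4-ol this road is shorter. The chosen plan sets against it a closed transition state with predictable sense, diastereomeric adducts that can be purified, and a geranyl group that is in place from the second step.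

**Alternative 2:** stereoconvergent nickel-catalysed Negishi arylation. The cut is C3–C1'. The racemic 3-bromochromanone A3 and the ring B arylzinc iodide A4 would couple under NiCl2·glyme and a chiral pybox ligand at low temperature to give the tetra-MOM ketone A5, which is identical with 25. This is the most convergent road and is clearly better in step economy: it is catalytic, needs no auxiliary, and its product is one step from 26. The weak points are two extrapolations in one step. The method is established for acyclic α-bromo ketones, whereas A3 is cyclic, carries a β-aryloxy group that can be lost by elimination (ring opening or chromone formation), and has a peri-OMOM beside the carbonyl. A4 has an OMOM group ortho to zinc, and ortho-substituted nucleophiles are the ones that couple slowly and with lower selectivity in this chemistry. The chosen plan is longer by about a third but relies on a reaction class that has been applied to ortho-alkoxy arylacetyl imides and aromatic aldehydes.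

**Alternative 3:** desymmetrising oxetane opening. The cut is O1–C2. A chiral phosphoric acid would activate the 3-aryloxetane A6, and the ring A iodophenol A7 would open one of the two enantiotopic CH2–O bonds to give the (S)-alcohol A8 with C3 set. Its merits are a catalytic, metal-free stereo-defining step and an easily made prochiral substrate. The weak points are the nucleophile and the end game. Intermolecular opening of oxetanes by a phenol oxygen is not a secure member of this reaction family, and the electron-rich A7 can also react through carbon. The C4–C4a bond is still missing in A8. Forming it requires raising the CH2OH to the carbonyl level and closing onto the aryl iodide under organometallic conditions, with C3 then α to a carbonyl and benzylic at the most basic stage of the route. The chosen plan makes the C–C bond first and closes the ring at oxygen under neutral conditions, at the price of a stoichiometric auxiliary and two steps for its attachment and removal.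

Key step: step 10

Remark: "geranyl" means (2E)-3,7-dimethylocta-2,6-dien-1-yl throughout. Compound 7 is assumed to be used as its commercial ether solution (it can also be made beforehand from ethyl bromoacetate and zinc dust).

## Route

Step 1
Reactants: 1 4,6-dibromobenzene-1,3-diol
Product: 2 1,5-dibromo-2,4-bis(methoxymethoxy)benzene
Conditions: MOMCl, iPr2NEt, CH2Cl2, 0 °C → rt
Reagents that add atoms: chloromethyl methyl ether, COCCl
Why: Williamson-type O-alkylation of both phenols (MOM protection); the acetals survive all later basic and organometallic steps and stabilise the ortho-lithio species of step 2.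

Step 2
Reactants: 2 1,5-dibromo-2,4-bis(methoxymethoxy)benzene; 3 geranyl bromide
Product: 6 1-bromo-5-geranyl-2,4-bis(methoxymethoxy)benzene, via aryllithium 4 (not isolated), via arylcopper 5 (not isolated)
Conditions: n-BuLi (1.05 equiv), THF, −78 °C; CuBr·SMe2 (1.0 equiv), −78 → −40 °C; 3, −78 → 0 °C
Reagents that add atoms: none
Why: Bromine–lithium exchange stops after one bromine because a second exchange on an already anionic ring is much slower; transmetalation to copper followed by SN2 allylic substitution at the primary carbon of 3 should give the linear geranyl arene with the E alkene unchanged.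

Step 3
Reactants: 6 1-bromo-5-geranyl-2,4-bis(methoxymethoxy)benzene; 7 ethyl (bromozincio)acetate, BrZnCH2CO2Et
Product: 8 ethyl 2-[5-geranyl-2,4-bis(methoxymethoxy)phenyl]acetate
Conditions: Pd2(dba)3 (2.5 mol %), XPhos (6 mol %), THF, 65 °C
Reagents that add atoms: none
Why: Palladium-catalysed α-arylation of a zinc ester enolate (Reformatsky-type Negishi coupling); the neutral zinc enolate leaves MOM acetals alone, the bulky biarylphosphine allows oxidative addition into the electron-rich ortho-substituted C–Br bond, and trisubstituted alkenes do not insert.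

Step 4
Reactants: 8 ethyl 2-[5-geranyl-2,4-bis(methoxymethoxy)phenyl]acetate
Product: 9 2-[5-geranyl-2,4-bis(methoxymethoxy)phenyl]acetic acid
Conditions: LiOH·H2O, THF/MeOH/H2O, rt; then 1 M HCl to pH 4, 0 °C
Reagents that add atoms: lithium hydroxide (aqueous), [Li+].[OH-]
Why: Ester saponification; brief cold acidification to pH 4 should spare the aryl MOM acetals.

Step 5
Reactants: 9 2-[5-geranyl-2,4-bis(methoxymethoxy)phenyl]acetic acid; 10 (S)-4-benzyl-1,3-oxazolidin-2-one
Product: 12 (S)-4-benzyl-3-{2-[5-geranyl-2,4-bis(methoxymethoxy)phenyl]acetyl}-1,3-oxazolidin-2-one, via mixed pivalic anhydride 11 (not isolated)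
Conditions: PivCl, Et3N, THF, −20 °C; then 10, LiCl, −20 °C → rt
Reagents that add atoms: none
Why: N-acylation of the oxazolidinone through a mixed pivalic anhydride with LiCl/Et3N activation; attack occurs at the less hindered arylacetyl carbonyl, and the acid chloride (prone to ketene formation with arylacetic acids) is avoided.

Step 6
Reactants: 13 2-methylbenzene-1,3-diol
Product: 14 1,3-bis(methoxymethoxy)-2-methylbenzene
Conditions: MOMCl, iPr2NEt, CH2Cl2, 0 °C → rt
Reagents that add atoms: chloromethyl methyl ether, COCCl
Why: MOM protection of both phenols by O-alkylation under amine base.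

Step 7
Reactants: 14 1,3-bis(methoxymethoxy)-2-methylbenzene
Product: 16 3,5-bis(methoxymethoxy)-4-methylphenol, via aryl pinacol boronate 15 (not isolated)
Conditions: [Ir(OMe)(cod)]2 (1.5 mol %), dtbpy (3 mol %), B2pin2, THF, 80 °C; then NaOH, 30% H2O2, THF/H2O, 0 °C
Reagents that add atoms: hydrogen peroxide, OO (the phenol oxygen); bis(pinacolato)diboron, CC1(C)OB(OC1(C)C)B1OC(C)(C)C(C)(C)O1 (boron of 15 only, lost on oxidation)
Why: Sterically controlled iridium-catalysed C–H borylation goes to the only ring C–H with no ortho substituent (C5, meta to both OMOM groups); alkaline peroxide then converts C–B into C–O by 1,2-aryl migration and gives the symmetric phenol.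

Step 8
Reactants: 16 3,5-bis(methoxymethoxy)-4-methylphenol
Product: 17 6-hydroxy-2,4-bis(methoxymethoxy)-3-methylbenzaldehyde
Conditions: MgCl2, Et3N, (CH2O)n, MeCN, reflux; aq NH4Cl work-up
Reagents that add atoms: paraformaldehyde (as formaldehyde), C=O
Why: Magnesium-mediated ortho-formylation of a phenol (Casnati–Skattebøl): the magnesium phenoxide delivers formaldehyde only ortho to the free OH and a second formaldehyde oxidises the benzylic alkoxide; the two ortho positions are equivalent, so one regioisomer results and the oxygen remote from the methyl group is fixed as the future O1.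

Step 9
Reactants: 17 6-hydroxy-2,4-bis(methoxymethoxy)-3-methylbenzaldehyde
Product: 18 6-(allyloxy)-2,4-bis(methoxymethoxy)-3-methylbenzaldehyde
Conditions: allyl bromide, K2CO3, DMF, rt
Reagents that add atoms: allyl bromide, C=CCBr
Why: Williamson O-allylation of the salicylaldehyde phenol; the allyl ether is orthogonal to MOM and is removed later under neutral palladium catalysis.

Step 10
Reactants: 12 (S)-4-benzyl-3-{2-[5-geranyl-2,4-bis(methoxymethoxy)phenyl]acetyl}-1,3-oxazolidin-2-one; 18 6-(allyloxy)-2,4-bis(methoxymethoxy)-3-methylbenzaldehyde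
Product: 21 (S)-4-benzyl-3-[(2S,3S)-3-[6-(allyloxy)-2,4-bis(methoxymethoxy)-3-methylphenyl]-2-[5-geranyl-2,4-bis(methoxymethoxy)phenyl]-3-hydroxypropanoyl]-1,3-oxazolidin-2-one, via boron Z-enolate 19 (not isolated), via boron aldolate 20 (not isolated)
Conditions: Bu2BOTf, iPr2NEt, CH2Cl2, −78 → 0 °C; 18 (excess), −78 → 0 °C; pH 7 buffer, MeOH, 30% H2O2, 0 °C
Reagents that add atoms: none
Why: Soft enolisation of 12 with Bu2BOTf and iPr2NEt should give only the Z boron enolate 19, because the E geometry would force the aryl group against the oxazolidinone. Aldehyde 18 binds to boron and the C3–C4 bond forms through a closed six-membered Zimmerman–Traxler chair; the closest known reaction type is the Evans syn aldol of arylacetyl oxazolidinones with aromatic aldehydes. No ring is closed. C3 is controlled by the auxiliary: boron has no free site to chelate the ring carbonyl, so the imide adopts the dipole-minimised rotamer, the benzyl group covers one enolate face, and the aldehyde adds to the other, giving 2S in 21, which becomes 3R in the chromanone when the CIP ranks of C2 and C4 exchange. C4 is controlled by the Z enolate geometry and the pseudo-equatorial aldehyde aryl group, giving the syn (2S,3S) adduct; this centre is temporary and is removed in step 14. The selectivity needed is facial and is secured by the (S)-benzyl auxiliary; the demand on reactivity comes from the di-ortho-oxygenated, electron-rich aldehyde and is met by excess 18, high concentration and warming to 0 °C before neutral oxidative cleavage of aldolate 20.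

Step 11
Reactants: 21 syn-aldol adduct
Product: 22 (1S,2R)-1-[6-(allyloxy)-2,4-bis(methoxymethoxy)-3-methylphenyl]-2-[5-geranyl-2,4-bis(methoxymethoxy)phenyl]propane-1,3-diol
Conditions: LiBH4, MeOH (1 equiv), THF, 0 °C
Reagents that add atoms: none
Why: Reductive cleavage of the N-acyl oxazolidinone: hydride attacks the exocyclic imide carbonyl, which becomes the C2 primary alcohol, and the auxiliary is released for recovery; no stereocentre is touched (the descriptor at the aryl-bearing carbon changes from S to R only through CIP ranking).

Step 12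
Reactants: 22 allyl-protected diol
Product: 23 (1S,2R)-1-[6-hydroxy-2,4-bis(methoxymethoxy)-3-methylphenyl]-2-[5-geranyl-2,4-bis(methoxymethoxy)phenyl]propane-1,3-diol
Conditions: Pd(PPh3)4 (5 mol %), morpholine, THF, rt
Reagents that add atoms: none
Why: Deallylation catalysed by zerovalent palladium (Tsuji–Trost ionisation of the aryl allyl ether, π-allyl capture by morpholine); the geranyl alkenes carry no leaving group, and the neutral conditions keep the MOM acetals and the benzylic carbinol intact.

Step 13
Reactants: 23 phenol diol
Product: 24 (3R,4S)-3-[5-geranyl-2,4-bis(methoxymethoxy)phenyl]-5,7-bis(methoxymethoxy)-6-methylchroman-4-ol (trans)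
Conditions: PPh3, DIAD, THF, 0 °C → rt
Reagents that add atoms: none
Why: Intramolecular Mitsunobu etherification: the phenol is the only acidic OH, the less hindered primary alcohol forms the oxyphosphonium ion and the phenoxide displaces it in a 6-exo-tet closure of O1–C2; the hindered secondary carbinol could only form a four-membered ring, and neither stereocentre takes part.

Step 14
Reactants: 24 trans-chroman-4-ol
Product: 25 (3R)-3-[5-geranyl-2,4-bis(methoxymethoxy)phenyl]-5,7-bis(methoxymethoxy)-6-methylchroman-4-one
Conditions: Dess–Martin periodinane, NaHCO3, CH2Cl2, 0 °C → rt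
Reagents that add atoms: none
Why: Dess–Martin oxidation of the secondary benzylic alcohol under bicarbonate buffer; the conditions are neither acidic nor basic enough to enolise the new ketone, so C3 should keep its configuration, and alkenes and acetals are inert.

Step 15
Reactants: 25 tetra-MOM isoflavanone
Product: 26 (3R)-3-[5-geranyl-2,4-dihydroxyphenyl]-5,7-dihydroxy-6-methylchroman-4-one
Conditions: ZnBr2, n-PrSH, CH2Cl2, 0 °C, 10–15 min
Reagents that add atoms: none
Why: Lewis acid/thiol cleavage of MOM acetals: ZnBr2 activates each acetal and propanethiol traps the methoxymethyl cation, so all four phenols should be freed within minutes at 0 °C; the short contact time is what protects the enolisable C3–H, the geranyl alkenes and the 2'-OH/C4=O pair.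

## Compound list

1 | 4,6-dibromobenzene-1,3-diol (4,6-dibromoresorcinol) | Oc1cc(O)c(Br)cc1Br | starting material
2 | 1,5-dibromo-2,4-bis(methoxymethoxy)benzene | COCOc1cc(OCOC)c(Br)cc1Br | intermediate
3 | geranyl bromide, (2E)-1-bromo-3,7-dimethylocta-2,6-diene | CC(C)=CCC/C(C)=C/CBr | starting material
4 | [5-bromo-2,4-bis(methoxymethoxy)phenyl]lithium (not isolated) | [Li]c1cc(Br)c(OCOC)cc1OCOC | intermediate
5 | [5-bromo-2,4-bis(methoxymethoxy)phenyl]copper (not isolated) | [Cu]c1cc(Br)c(OCOC)cc1OCOC | intermediate
6 | 1-bromo-5-[(2E)-3,7-dimethylocta-2,6-dien-1-yl]-2,4-bis(methoxymethoxy)benzene | CC(C)=CCC/C(C)=C/Cc1cc(Br)c(OCOC)cc1OCOC | intermediate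
7 | ethyl (bromozincio)acetate, BrZnCH2CO2Et | CCOC(=O)C[Zn]Br | starting material
8 | ethyl 2-{5-[(2E)-3,7-dimethylocta-2,6-dien-1-yl]-2,4-bis(methoxymethoxy)phenyl}acetate | CC(C)=CCC/C(C)=C/Cc1cc(CC(=O)OCC)c(OCOC)cc1OCOC | intermediate
9 | 2-{5-[(2E)-3,7-dimethylocta-2,6-dien-1-yl]-2,4-bis(methoxymethoxy)phenyl}acetic acid | CC(C)=CCC/C(C)=C/Cc1cc(CC(=O)O)c(OCOC)cc1OCOC | intermediate
10 | (S)-4-benzyl-1,3-oxazolidin-2-one | O=C1N[C@@H](Cc2ccccc2)CO1 | starting material
11 | mixed anhydride of 9 with pivalic acid (not isolated) | CC(C)=CCC/C(C)=C/Cc1cc(CC(=O)OC(=O)C(C)(C)C)c(OCOC)cc1OCOC | intermediate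
12 | (S)-4-benzyl-3-{2-[5-geranyl-2,4-bis(methoxymethoxy)phenyl]acetyl}-1,3-oxazolidin-2-one | CC(C)=CCC/C(C)=C/Cc1cc(CC(=O)N2C(=O)OC[C@@H]2Cc2ccccc2)c(OCOC)cc1OCOC | intermediate
13 | 2-methylbenzene-1,3-diol (2-methylresorcinol) | Cc1c(O)cccc1O | starting material
14 | 1,3-bis(methoxymethoxy)-2-methylbenzene | COCOc1cccc(OCOC)c1C | intermediate
15 | 2-[3,5-bis(methoxymethoxy)-4-methylphenyl]-4,4,5,5-tetramethyl-1,3,2-dioxaborolane (not isolated) | COCOc1cc(B2OC(C)(C)C(C)(C)O2)cc(OCOC)c1C | intermediate
16 | 3,5-bis(methoxymethoxy)-4-methylphenol | COCOc1cc(O)cc(OCOC)c1C | intermediate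
17 | 6-hydroxy-2,4-bis(methoxymethoxy)-3-methylbenzaldehyde | COCOc1cc(O)c(C=O)c(OCOC)c1C | intermediate
18 | 6-(allyloxy)-2,4-bis(methoxymethoxy)-3-methylbenzaldehyde | C=CCOc1cc(OCOC)c(C)c(OCOC)c1C=O | intermediate
19 | dibutylboron (Z)-enolate of 12: (S)-4-benzyl-3-[(Z)-1-(dibutylboranyloxy)-2-(5-geranyl-2,4-bis(methoxymethoxy)phenyl)ethenyl]-1,3-oxazolidin-2-one (not isolated) | CC(C)=CCC/C(C)=C/Cc1cc(/C=C(\OB(CCCC)CCCC)N2C(=O)OC[C@@H]2Cc2ccccc2)c(OCOC)cc1OCOC | intermediate
20 | dibutylboron aldolate of 21 (O–BBu2 on the carbinol oxygen; 2S,3S; not isolated) | CC(C)=CCC/C(C)=C/Cc1cc([C@@H]([C@H](OB(CCCC)CCCC)c2c(OCC=C)cc(OCOC)c(C)c2OCOC)C(=O)N2C(=O)OC[C@@H]2Cc2ccccc2)c(OCOC)cc1OCOC | intermediate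
21 | (S)-4-benzyl-3-[(2S,3S)-3-[6-(allyloxy)-2,4-bis(methoxymethoxy)-3-methylphenyl]-2-[5-geranyl-2,4-bis(methoxymethoxy)phenyl]-3-hydroxypropanoyl]-1,3-oxazolidin-2-one | CC(C)=CCC/C(C)=C/Cc1cc([C@@H]([C@H](O)c2c(OCC=C)cc(OCOC)c(C)c2OCOC)C(=O)N2C(=O)OC[C@@H]2Cc2ccccc2)c(OCOC)cc1OCOC | intermediate
22 | (1S,2R)-1-[6-(allyloxy)-2,4-bis(methoxymethoxy)-3-methylphenyl]-2-[5-geranyl-2,4-bis(methoxymethoxy)phenyl]propane-1,3-diol | CC(C)=CCC/C(C)=C/Cc1cc([C@@H]([C@H](O)c2c(OCC=C)cc(OCOC)c(C)c2OCOC)CO)c(OCOC)cc1OCOC | intermediate
23 | (1S,2R)-1-[6-hydroxy-2,4-bis(methoxymethoxy)-3-methylphenyl]-2-[5-geranyl-2,4-bis(methoxymethoxy)phenyl]propane-1,3-diol | CC(C)=CCC/C(C)=C/Cc1cc([C@@H]([C@H](O)c2c(O)cc(OCOC)c(C)c2OCOC)CO)c(OCOC)cc1OCOC | intermediate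
24 | (3R,4S)-3-[5-geranyl-2,4-bis(methoxymethoxy)phenyl]-5,7-bis(methoxymethoxy)-6-methylchroman-4-ol | CC(C)=CCC/C(C)=C/Cc1cc([C@@H]2COc3cc(OCOC)c(C)c(OCOC)c3[C@H]2O)c(OCOC)cc1OCOC | intermediate
25 | (3R)-3-[5-geranyl-2,4-bis(methoxymethoxy)phenyl]-5,7-bis(methoxymethoxy)-6-methylchroman-4-one | CC(C)=CCC/C(C)=C/Cc1cc([C@@H]2COc3cc(OCOC)c(C)c(OCOC)c3C2=O)c(OCOC)cc1OCOC | intermediate
26 | (3R)-3-{5-[(2E)-3,7-dimethylocta-2,6-dien-1-yl]-2,4-dihydroxyphenyl}-5,7-dihydroxy-6-methyl-2,3-dihydro-4H-chromen-4-one | CC(C)=CCC/C(C)=C/Cc1cc([C@@H]2COc3cc(O)c(C)c(O)c3C2=O)c(O)cc1O | target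

## Step count and risks

Total step count: 15. Longest linear sequence: 11 steps (steps 1–5, then 10–15, from 1). The ring A branch (steps 6–9) has 4 steps.

**Step 10 (key step).** The most likely failure is slow C–C bond formation. The aldehyde carbon of 18 sits between two ortho oxygens and receives electron density from three donors, so addition to the boron enolate may stall. Long times at 0 °C or above invite retro-aldol equilibration, with loss of the syn preference, and cleavage of MOM acetals by the boron Lewis acid. The fallback makes the aldehyde a better electrophile by masking the future O1 as an acceptor ester instead of a donor ether. It sets out from 17, which with PivCl, Et3N and DMAP gives 2-formyl-3,5-bis(methoxymethoxy)-4-methylphenyl 2,2-dimethylpropanoate F1. The same boron aldol with 12 gives (S)-4-benzyl-3-[(2S,3S)-3-hydroxy-3-[2,4-bis(methoxymethoxy)-3-methyl-6-(pivaloyloxy)phenyl]-2-[5-geranyl-2,4-bis(methoxymethoxy)phenyl]propanoyl]-1,3-oxazolidin-2-one F2. Excess LiBH4 then removes the auxiliary and the aryl ester together; an acyl shift to the benzylic oxygen would not matter, because either ester is reduced. The fallback comes back to the route at 23, one step shorter.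

**Step 15.** Three processes threaten the final unmasking. The first is partial epimerisation of C3 through Lewis-acid-assisted enolisation. The second is acid-triggered addition of the 4'-oxygen to the geranyl alkene. The third is incomplete cleavage that forces longer exposure. The fallback exchanges the protecting groups on the finished skeleton for fluoride-labile ones. It sets out from 25: TESOTf and 2,2'-bipyridyl in CH2Cl2 at 0 °C convert aryl MOM ethers directly into aryl silyl ethers, and the base is too weak to enolise the ketone. The methoxy group leaves as methoxytriethylsilane and the methylene carbon as formaldehyde on aqueous work-up. This gives (3R)-3-[5-geranyl-2,4-bis(triethylsilyloxy)phenyl]-6-methyl-5,7-bis(triethylsilyloxy)chroman-4-one F3. HF·pyridine in THF/pyridine at 0 °C then frees the phenols, and the fallback comes back at 26.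

**Step 13.** The benzylic C4 carbinol is pushed by O5, O7 and the phenoxide. It may therefore be activated or ionise under the Mitsunobu conditions, leading to loss of water across C3–C4 (which destroys the stereocentre) or to intermolecular etherification. The fallback separates activation from ring closure and never activates in the presence of the free phenol. It sets out from 22: TsCl and pyridine at 0 °C sulfonylate only the primary alcohol and give (2R,3S)-3-[6-(allyloxy)-2,4-bis(methoxymethoxy)-3-methylphenyl]-2-[5-geranyl-2,4-bis(methoxymethoxy)phenyl]-3-hydroxypropyl 4-methylbenzenesulfonate F4. Pd(PPh3)4 with K2CO3 in MeOH then removes the allyl group, and the resulting (2R,3S)-3-hydroxy-3-[6-hydroxy-2,4-bis(methoxymethoxy)-3-methylphenyl]-2-[5-geranyl-2,4-bis(methoxymethoxy)phenyl]propyl 4-methylbenzenesulfonate F5 (not isolated) closes as its phenoxide by a 6-exo-tet Williamson reaction. The fallback comes back at 24.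

**Step 11.** The aldolate formed on contact with LiBH4 can fragment by retro-aldol before hydride is delivered, because the leaving arylacetyl enolate is stabilised and the aldehyde is electron-rich. This would return 12 and 18 or epimerise the adduct. The fallback removes the free alkoxide. It sets out from 21: TBSOTf and 2,6-lutidine give (S)-4-benzyl-3-[(2S,3S)-3-[6-(allyloxy)-2,4-bis(methoxymethoxy)-3-methylphenyl]-3-(tert-butyldimethylsilyloxy)-2-[5-geranyl-2,4-bis(methoxymethoxy)phenyl]propanoyl]-1,3-oxazolidin-2-one F6. LiBH4 gives (2R,3S)-3-[6-(allyloxy)-2,4-bis(methoxymethoxy)-3-methylphenyl]-3-(tert-butyldimethylsilyloxy)-2-[5-geranyl-2,4-bis(methoxymethoxy)phenyl]propan-1-ol F7. TBAF in THF removes the silyl group, and the fallback comes back at 22.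

**Step 3.** Oxidative addition into the electron-rich, ortho-substituted C–Br bond may be slow, so protodebromination and self-condensation of the zinc enolate could take over. The fallback builds the two-carbon arm by organolithium chemistry and oxidation instead of cross-coupling. It sets out from 6: n-BuLi at −78 °C gives [5-geranyl-2,4-bis(methoxymethoxy)phenyl]lithium F8. Oxirane (with catalytic CuBr·SMe2) gives 2-[5-geranyl-2,4-bis(methoxymethoxy)phenyl]ethan-1-ol F9. Dess–Martin oxidation gives 2-[5-geranyl-2,4-bis(methoxymethoxy)phenyl]acetaldehyde F10. Pinnick oxidation (NaClO2, NaH2PO4, excess 2-methyl-2-butene, t-BuOH/H2O) then gives the acid, and the fallback comes back at 9, bypassing 8.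

## Further compounds

F1 | step 10 | 2-formyl-3,5-bis(methoxymethoxy)-4-methylphenyl 2,2-dimethylpropanoate | CC(C)(C)C(=O)Oc1cc(OCOC)c(C)c(OCOC)c1C=O
F2 | step 10 | (S)-4-benzyl-3-[(2S,3S)-3-hydroxy-3-[2,4-bis(methoxymethoxy)-3-methyl-6-(pivaloyloxy)phenyl]-2-[5-geranyl-2,4-bis(methoxymethoxy)phenyl]propanoyl]-1,3-oxazolidin-2-one | CC(C)=CCC/C(C)=C/Cc1cc([C@@H]([C@H](O)c2c(OC(=O)C(C)(C)C)cc(OCOC)c(C)c2OCOC)C(=O)N2C(=O)OC[C@@H]2Cc2ccccc2)c(OCOC)cc1OCOC
F3 | step 15 | (3R)-3-[5-geranyl-2,4-bis(triethylsilyloxy)phenyl]-6-methyl-5,7-bis(triethylsilyloxy)chroman-4-one | CC(C)=CCC/C(C)=C/Cc1cc([C@@H]2COc3cc(O[Si](CC)(CC)CC)c(C)c(O[Si](CC)(CC)CC)c3C2=O)c(O[Si](CC)(CC)CC)cc1O[Si](CC)(CC)CC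
F4 | step 13 | (2R,3S)-3-[6-(allyloxy)-2,4-bis(methoxymethoxy)-3-methylphenyl]-2-[5-geranyl-2,4-bis(methoxymethoxy)phenyl]-3-hydroxypropyl 4-methylbenzenesulfonate | CC(C)=CCC/C(C)=C/Cc1cc([C@@H]([C@H](O)c2c(OCC=C)cc(OCOC)c(C)c2OCOC)COS(=O)(=O)c2ccc(C)cc2)c(OCOC)cc1OCOC
F5 | step 13 | (2R,3S)-3-hydroxy-3-[6-hydroxy-2,4-bis(methoxymethoxy)-3-methylphenyl]-2-[5-geranyl-2,4-bis(methoxymethoxy)phenyl]propyl 4-methylbenzenesulfonate | CC(C)=CCC/C(C)=C/Cc1cc([C@@H]([C@H](O)c2c(O)cc(OCOC)c(C)c2OCOC)COS(=O)(=O)c2ccc(C)cc2)c(OCOC)cc1OCOC
F6 | step 11 | (S)-4-benzyl-3-[(2S,3S)-3-[6-(allyloxy)-2,4-bis(methoxymethoxy)-3-methylphenyl]-3-(tert-butyldimethylsilyloxy)-2-[5-geranyl-2,4-bis(methoxymethoxy)phenyl]propanoyl]-1,3-oxazolidin-2-one | CC(C)=CCC/C(C)=C/Cc1cc([C@@H]([C@H](O[Si](C)(C)C(C)(C)C)c2c(OCC=C)cc(OCOC)c(C)c2OCOC)C(=O)N2C(=O)OC[C@@H]2Cc2ccccc2)c(OCOC)cc1OCOC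
F7 | step 11 | (2R,3S)-3-[6-(allyloxy)-2,4-bis(methoxymethoxy)-3-methylphenyl]-3-(tert-butyldimethylsilyloxy)-2-[5-geranyl-2,4-bis(methoxymethoxy)phenyl]propan-1-ol | CC(C)=CCC/C(C)=C/Cc1cc([C@@H]([C@H](O[Si](C)(C)C(C)(C)C)c2c(OCC=C)cc(OCOC)c(C)c2OCOC)CO)c(OCOC)cc1OCOC
F8 | step 3 | [5-geranyl-2,4-bis(methoxymethoxy)phenyl]lithium | CC(C)=CCC/C(C)=C/Cc1cc([Li])c(OCOC)cc1OCOC
F9 | step 3 | 2-[5-geranyl-2,4-bis(methoxymethoxy)phenyl]ethan-1-ol | CC(C)=CCC/C(C)=C/Cc1cc(CCO)c(OCOC)cc1OCOC
F10 | step 3 | 2-[5-geranyl-2,4-bis(methoxymethoxy)phenyl]acetaldehyde | CC(C)=CCC/C(C)=C/Cc1cc(CC=O)c(OCOC)cc1OCOC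
A1 | alternative 1 | 3-[5-bromo-2,4-bis(methoxymethoxy)phenyl]-5,7-bis(methoxymethoxy)-6-methyl-2H-chromene | Brc1cc(C2=Cc3c(OCOC)c(C)c(OCOC)cc3OC2)c(OCOC)cc1OCOC
A2 | alternative 1 | (3R,4S)-3-[5-bromo-2,4-bis(methoxymethoxy)phenyl]-5,7-bis(methoxymethoxy)-6-methylchroman-4-ol | Brc1cc([C@@H]2COc3cc(OCOC)c(C)c(OCOC)c3[C@H]2O)c(OCOC)cc1OCOC
A3 | alternative 2 | rac-3-bromo-5,7-bis(methoxymethoxy)-6-methylchroman-4-one | COCOc1cc2OCC(Br)C(=O)c2c(OCOC)c1C
A4 | alternative 2 | [5-geranyl-2,4-bis(methoxymethoxy)phenyl]zinc iodide | CC(C)=CCC/C(C)=C/Cc1cc([Zn]I)c(OCOC)cc1OCOC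
A5 | alternative 2 | (3R)-3-[5-geranyl-2,4-bis(methoxymethoxy)phenyl]-5,7-bis(methoxymethoxy)-6-methylchroman-4-one (identical with 25) | CC(C)=CCC/C(C)=C/Cc1cc([C@@H]2COc3cc(OCOC)c(C)c(OCOC)c3C2=O)c(OCOC)cc1OCOC
A6 | alternative 3 | 3-[5-geranyl-2,4-bis(methoxymethoxy)phenyl]oxetane | CC(C)=CCC/C(C)=C/Cc1cc(C2COC2)c(OCOC)cc1OCOC
A7 | alternative 3 | 2-iodo-3,5-bis(methoxymethoxy)-4-methylphenol | Oc1cc(OCOC)c(C)c(OCOC)c1I
A8 | alternative 3 | (S)-2-[5-geranyl-2,4-bis(methoxymethoxy)phenyl]-3-[2-iodo-3,5-bis(methoxymethoxy)-4-methylphenoxy]propan-1-ol | CC(C)=CCC/C(C)=C/Cc1cc([C@@H](CO)COc2cc(OCOC)c(C)c(OCOC)c2I)c(OCOC)cc1OCOC
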